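**Plan**
1. Benzofuran numbering of the target is used: O1, C2, C3, C3a, C4(=O), C5(CH3)2, C6(=O), C7(acyl), C7a. After removal of a silyl ether on the tertiary alcohol, the six-membered ring is cut at C5–C6 and C7–C7a together. This gives a C6–C7 acylketene unit carrying the (R)-2-methylbutanoyl group and a γ-butyrolactone (O1, C2, C3, C3a, C7a) that bears prenyl and isobutyryl (C4, C5) on C3a.
2. Enabling feature: C7a, the oxygen-bearing enol-ether carbon of the dihydrofuran ring, is a lactone carbonyl in disguise. C3a and C5 are both quaternary, so the lactone partner has a single acidic C–H (the future C5) and the annulated trione cannot aromatise.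
3. The lactone is cut at C3a–C4 (aldol, then oxidation), at O1–C2 (epoxide opening by the carboxyl group) and at C3–C3a (acid dianion plus 2,3-epoxygeranyl iodide).
4. Forward order: epoxide, then γ-lactone (the future dihydrofuran ring), then quaternary C3a, then the six-membered ring by a formal [4+2] annulation with re-closure of the dihydrofuran, then desilylation.
5. Stereochemistry: C2 and the carbinol carbon come from Sharpless epoxidation of geraniol (C2 is inverted on lactonisation). C3a is set by addition to the lactone enolate anti to the C2 substituent. The acyl stereocentre comes from (R)-2-methylbutanoic acid.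

Key step: step 9

Remark: 5-methylhex-4-enoic acid and (R)-2-methylbutanoic acid are taken as purchased; intermediates that exist as keto/enol mixtures are drawn as one tautomer.

**Step 1**
Reactants: 1 geraniol
Product: 2 (2S,3S)-2,3-epoxygeraniol
Conditions: Ti(OiPr)4 (5 mol%), L-(+)-diethyl tartrate (6 mol%), t-BuOOH, 4 Å MS, CH2Cl2, −20 °C
Reagents that add atoms: tert-butyl hydroperoxide, CC(C)(C)OO
Why: Sharpless asymmetric epoxidation; the catalyst formed from Ti(OiPr)4 and L-(+)-diethyl tartrate binds the allylic alcohol and should deliver oxygen to one face of the 2,3-olefin only (2S,3S), leaving the 6,7-olefin untouched and setting both oxygen-bearing stereocentres of the target.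

**Step 2**
Reactants: 2 (2S,3S)-2,3-epoxygeraniol
Product: 3 (2S,3R)-3-(iodomethyl)-2-methyl-2-(4-methylpent-3-en-1-yl)oxirane
Conditions: I2, PPh3, imidazole, CH2Cl2, 0 °C
Reagents that add atoms: iodine, II
Why: Appel-type iodination; iodide displaces the alkoxyphosphonium at the primary carbon and the epoxide carbons are not involved (the label at the ring CH changes from S to R only because CH2I outranks the ring carbon).

**Step 3**
Reactants: 3 (2S,3R)-3-(iodomethyl)-2-methyl-2-(4-methylpent-3-en-1-yl)oxirane; 4 5-methylhex-4-enoic acid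
Product: 6 (5R)-5-[(2S)-2-hydroxy-6-methylhept-5-en-2-yl]-3-(3-methylbut-2-en-1-yl)oxolan-2-one (both C3 epimers), via epoxy acid 5 (not isolated)
Conditions: 4, LiN(iPr)2 (2.1 equiv), THF, DMPU, −78 → 0 °C; 3, −78 → −20 °C; then 1 M HCl to pH 3, EtOAc, rt
Reagents that add atoms: none
Why: Alkylation of a carboxylic acid dianion at its α-carbon by SN2 at the primary iodide (the neopentyl-type epoxide carbon is much slower), then acid-induced lactonisation of the γ,δ-epoxy acid by 5-exo attack of the carboxyl group at the secondary epoxide carbon with inversion (S to R); the tertiary carbinol (S) is untouched and the C3 epimers converge in step 5.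

**Step 4**
Reactants: 6 hydroxy lactone
Product: 7 (5R)-3-(3-methylbut-2-en-1-yl)-5-[(2S)-6-methyl-2-(triethylsilyloxy)hept-5-en-2-yl]oxolan-2-one (both C3 epimers)
Conditions: Et3SiOTf, 2,6-lutidine, CH2Cl2, −78 → 0 °C
Reagents that add atoms: triethylsilyl trifluoromethanesulfonate, CC[Si](CC)(CC)OS(=O)(=O)C(F)(F)F
Why: Silyl triflate silylation of the hindered tertiary alcohol; the ether keeps this oxygen from attacking the lactone under base and from closing a six-membered enol ether in step 9.

**Step 5**
Reactants: 7 silylated lactone; 8 2-methylpropanal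
Product: 9 (3R,5R)-3-(1-hydroxy-2-methylpropyl)-3-(3-methylbut-2-en-1-yl)-5-[(2S)-6-methyl-2-(triethylsilyloxy)hept-5-en-2-yl]oxolan-2-one (both carbinol epimers)
Conditions: LiN(iPr)2, THF, −78 °C; 8; AcOH, −78 °C
Reagents that add atoms: none
Why: Aldol addition of the tetrasubstituted lithium lactone enolate; the aldehyde should add to the enolate face anti to the bulky C5 substituent (1,3-induction as in sequential alkylation of γ-substituted butyrolactones), which puts the new C–C bond trans and the prenyl group cis to the side chain (3R).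

**Step 6**
Reactants: 9 aldol adduct
Product: 10 (3R,5R)-3-(2-methylpropanoyl)-3-(3-methylbut-2-en-1-yl)-5-[(2S)-6-methyl-2-(triethylsilyloxy)hept-5-en-2-yl]oxolan-2-one
Conditions: Dess–Martin periodinane, pyridine, CH2Cl2, 0 °C → rt
Reagents that add atoms: none
Why: Dess–Martin oxidation of the secondary alcohol to the ketone; the α-carbon is quaternary, so nothing can epimerise and both carbinol epimers converge.

**Step 7**
Reactants: 11 (2R)-2-methylbutanoic acid; 12 Meldrum's acid
Product: 13 5-[(2R)-1-hydroxy-2-methylbutylidene]-2,2-dimethyl-1,3-dioxane-4,6-dione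
Conditions: DCC, DMAP, CH2Cl2, 0 °C → rt
Reagents that add atoms: none
Why: Carbodiimide-mediated C-acylation of Meldrum's acid; the α-stereocentre of a simple α-alkyl acid should be retained under these mild conditions.

**Step 8**
Reactants: 13 acyl Meldrum's acid
Product: 14 S-phenyl (4R)-4-methyl-3-oxohexanethioate
Conditions: PhSH, toluene, 90 °C
Reagents that add atoms: thiophenol, Sc1ccccc1
Why: Thermal retro-[4+2] loss of acetone and CO2 from the acyl Meldrum's acid gives the acylketene, which the thiol captures under neutral conditions that do not touch the stereocentre.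

**Step 9**
Reactants: 10 keto lactone; 14 S-phenyl (4R)-4-methyl-3-oxohexanethioate
Product: 18 (2R,3aS)-5,5-dimethyl-7-[(2R)-2-methylbutanoyl]-3a-(3-methylbut-2-en-1-yl)-2-[(2S)-6-methyl-2-(triethylsilyloxy)hept-5-en-2-yl]-3,3a-dihydro-1-benzofuran-4,6(2H,5H)-dione, via acylketene 15 (not isolated), via triketo lactone 16 (not isolated), via hydroxy acyltrione 17 (not isolated)
Conditions: 10, KN(SiMe3)2 (1.05 equiv), THF, −78 °C; add 14 pre-treated with KN(SiMe3)2 (1.0 equiv), THF, −78 °C; −78 → 45 °C; then AcOH (3 equiv), PPTS (0.2 equiv), toluene, 45 °C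
Reagents that add atoms: none
Why: Proposed new method: the closest known reaction types are the E1cB acyl transfer of aryl and thiol 3-oxo esters through acylketenes, the C-acylation of tetrasubstituted enolates by ketenes, the base-induced lactone-to-1,3-dione acyl transfer (Dieckmann type) and the acid-catalysed closure of hydroxyalkyl 1,3-diones to cyclic vinylogous esters, here run as one formal [4+2] annulation. Mechanism: on warming, the enolate of 14 expels thiophenoxide to give acylketene 15 (recapture by thiophenoxide only regenerates it); the CMe2 carbon of the enolate of 10 adds to the sp carbon of 15 (first bond, C5–C6) to give the diketonate of 16, whose central carbon attacks the lactone carbonyl (second bond, C7–C7a) so that the lactone opens to the trione anion of 17, and acid then re-forms the O1–C7a bond with loss of water. Ring closures: the carbocycle closes 6-exo-trig, helped by the two quaternary carbons in the chain, and the dihydrofuran is re-closed by 5-exo-trig hemiketalisation at C7a followed by dehydration towards C7. No stereocentre is created: C2, C3a and the carbinol carbon are carried in from 10, and the (R)-2-methylbutanoyl centre should be safe because its carbonyl neighbour is at every stage part of an enolate or a ketene, never a free ketone facing strong base. Selectivity needed: carbon over oxygen acylation of the hindered enolate, secured because the O-acyl adduct is an enol 3-oxo ester that reverts to 15 by the same E1cB path while the C-adduct is drained to the strongly acidic acyl trione; and enol ether formation only at C7a from the secondary oxygen, secured because the other carbonyl within reach (C4) lies between two quaternary carbons and cannot enolise and the tertiary oxygen is silylated.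

**Step 10**
Reactants: 18 silyl ether of the target
Product: 19 (2R,3aS)-2-[(2S)-2-hydroxy-6-methylhept-5-en-2-yl]-5,5-dimethyl-7-[(2R)-2-methylbutanoyl]-3a-(3-methylbut-2-en-1-yl)-3,3a-dihydro-1-benzofuran-4,6(2H,5H)-dione
Conditions: HF·pyridine, pyridine, THF, 0 °C → rt
Reagents that add atoms: none
Why: Fluoride cleavage of the tertiary triethylsilyl ether; the vinylogous ester, the trisubstituted olefins and all stereocentres should be inert to buffered HF.

**Compound list**
1 | geraniol, (2E)-3,7-dimethylocta-2,6-dien-1-ol | CC(C)=CCC/C(C)=C/CO | starting material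
2 | (2S,3S)-2,3-epoxygeraniol, [(2S,3S)-3-methyl-3-(4-methylpent-3-en-1-yl)oxiran-2-yl]methanol | OC[C@@H]1O[C@@]1(C)CCC=C(C)C | intermediate
3 | (2S,3R)-3-(iodomethyl)-2-methyl-2-(4-methylpent-3-en-1-yl)oxirane | IC[C@@H]1O[C@@]1(C)CCC=C(C)C | intermediate
4 | 5-methylhex-4-enoic acid | CC(C)=CCCC(=O)O | starting material
5 | 5-methyl-2-{[(2S,3S)-3-methyl-3-(4-methylpent-3-en-1-yl)oxiran-2-yl]methyl}hex-4-enoic acid (both C2 epimers) | OC(=O)C(CC=C(C)C)C[C@@H]1O[C@@]1(C)CCC=C(C)C | intermediate
6 | (5R)-5-[(2S)-2-hydroxy-6-methylhept-5-en-2-yl]-3-(3-methylbut-2-en-1-yl)oxolan-2-one (both C3 epimers) | O=C1O[C@@H]([C@@](C)(O)CCC=C(C)C)CC1CC=C(C)C | intermediate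
7 | (5R)-3-(3-methylbut-2-en-1-yl)-5-[(2S)-6-methyl-2-(triethylsilyloxy)hept-5-en-2-yl]oxolan-2-one (both C3 epimers) | O=C1O[C@@H]([C@@](C)(O[Si](CC)(CC)CC)CCC=C(C)C)CC1CC=C(C)C | intermediate
8 | 2-methylpropanal | CC(C)C=O | starting material
9 | (3R,5R)-3-(1-hydroxy-2-methylpropyl)-3-(3-methylbut-2-en-1-yl)-5-[(2S)-6-methyl-2-(triethylsilyloxy)hept-5-en-2-yl]oxolan-2-one (both carbinol epimers) | O=C1O[C@@H]([C@@](C)(O[Si](CC)(CC)CC)CCC=C(C)C)C[C@]1(CC=C(C)C)C(O)C(C)C | intermediate
10 | (3R,5R)-3-(2-methylpropanoyl)-3-(3-methylbut-2-en-1-yl)-5-[(2S)-6-methyl-2-(triethylsilyloxy)hept-5-en-2-yl]oxolan-2-one | O=C1O[C@@H]([C@@](C)(O[Si](CC)(CC)CC)CCC=C(C)C)C[C@]1(CC=C(C)C)C(=O)C(C)C | intermediate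
11 | (2R)-2-methylbutanoic acid | CC[C@@H](C)C(=O)O | starting material
12 | Meldrum's acid, 2,2-dimethyl-1,3-dioxane-4,6-dione | CC1(C)OC(=O)CC(=O)O1 | starting material
13 | 5-[(2R)-1-hydroxy-2-methylbutylidene]-2,2-dimethyl-1,3-dioxane-4,6-dione | CC[C@@H](C)C(O)=C1C(=O)OC(C)(C)OC1=O | intermediate
14 | S-phenyl (4R)-4-methyl-3-oxohexanethioate | CC[C@@H](C)C(=O)CC(=O)Sc1ccccc1 | intermediate
15 | (4R)-4-methylhex-1-ene-1,3-dione (acylketene) | CC[C@@H](C)C(=O)C=C=O | intermediate
16 | (3R,5R)-3-(3-methylbut-2-en-1-yl)-5-[(2S)-6-methyl-2-(triethylsilyloxy)hept-5-en-2-yl]-3-[(6R)-2,2,6-trimethyl-3,5-dioxooctanoyl]oxolan-2-one (formed as its potassium enolate) | O=C1O[C@@H]([C@@](C)(O[Si](CC)(CC)CC)CCC=C(C)C)C[C@]1(CC=C(C)C)C(=O)C(C)(C)C(=O)CC(=O)[C@H](C)CC | intermediate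
17 | (6S)-6-[(2R,3S)-2-hydroxy-3,7-dimethyl-3-(triethylsilyloxy)oct-6-en-1-yl]-4,4-dimethyl-2-[(2R)-2-methylbutanoyl]-6-(3-methylbut-2-en-1-yl)cyclohexane-1,3,5-trione (drawn as the C1 enol) | CC[C@@H](C)C(=O)C1=C(O)[C@@](C[C@@H](O)[C@@](C)(O[Si](CC)(CC)CC)CCC=C(C)C)(CC=C(C)C)C(=O)C(C)(C)C1=O | intermediate
18 | (2R,3aS)-5,5-dimethyl-7-[(2R)-2-methylbutanoyl]-3a-(3-methylbut-2-en-1-yl)-2-[(2S)-6-methyl-2-(triethylsilyloxy)hept-5-en-2-yl]-3,3a-dihydro-1-benzofuran-4,6(2H,5H)-dione | CC[C@@H](C)C(=O)C1=C2O[C@@H]([C@@](C)(O[Si](CC)(CC)CC)CCC=C(C)C)C[C@]2(CC=C(C)C)C(=O)C(C)(C)C1=O | intermediate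
19 | (2R,3aS)-2-[(2S)-2-hydroxy-6-methylhept-5-en-2-yl]-5,5-dimethyl-7-[(2R)-2-methylbutanoyl]-3a-(3-methylbut-2-en-1-yl)-3,3a-dihydro-1-benzofuran-4,6(2H,5H)-dione | CC[C@@H](C)C(=O)C1=C2O[C@@H]([C@@](C)(O)CCC=C(C)C)C[C@]2(CC=C(C)C)C(=O)C(C)(C)C1=O | target

**Step count and risks**
Total step count: 10. Longest linear sequence: 8 steps (steps 1–6, 9 and 10, from geraniol).

Steps most likely to fail:

1. Step 9 (Proposed new method). The transient acylketene may be captured at the enolate oxygen or consumed by self-condensation instead of reacting at the hindered enolate carbon, and the ring closure onto the hindered lactone carbonyl may stall. The fallback uses known dearomatisation chemistry, sets out from 11 and 3 and comes back at 19. Acid 11 with SOCl2 gives (2R)-2-methylbutanoyl chloride F1. Friedel–Crafts acylation of phloroglucinol (AlCl3, PhNO2/CH2Cl2) gives (2R)-2-methyl-1-(2,4,6-trihydroxyphenyl)butan-1-one F2. Geminal C-methylation (NaOMe, MeI, MeOH) dearomatises the ring to 4,4-dimethyl-2-[(2R)-2-methylbutanoyl]cyclohexane-1,3,5-trione F3. C-prenylation (prenyl bromide, aqueous KOH) gives 4,4-dimethyl-2-[(2R)-2-methylbutanoyl]-6-(3-methylbut-2-en-1-yl)cyclohexane-1,3,5-trione F4. Alkylation of the sodium salt of F4 (NaH, DMF) with epoxy iodide 3 at the prenyl-bearing carbon, followed in the same flask by 5-exo opening of the epoxide by the neighbouring enolate oxygen with inversion, should give 19 together with its C3a epimer; the two are separated by chromatography. This fallback gives up control of C3a.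

2. Step 3. The dianion may attack the epoxide or open it by elimination to an allylic alkoxide instead of displacing the iodide, and the lactonisation may open the epoxide 6-endo at the tertiary carbon. The fallback replaces the alkylation by an olefination, sets out from 2 and comes back at 7. Oxidation of 2 (SO3·pyridine, DMSO, Et3N) gives (2R,3S)-3-methyl-3-(4-methylpent-3-en-1-yl)oxirane-2-carbaldehyde F5. Wittig reaction with Ph3P=CHCO2Me gives methyl (2E)-3-[(2S,3S)-3-methyl-3-(4-methylpent-3-en-1-yl)oxiran-2-yl]prop-2-enoate F6. Diimide (KO2CN=NCO2K, AcOH) should reduce only the conjugated disubstituted olefin, giving methyl 3-[(2S,3S)-3-methyl-3-(4-methylpent-3-en-1-yl)oxiran-2-yl]propanoate F7. LiOH and then mild acid close (5R)-5-[(2S)-2-hydroxy-6-methylhept-5-en-2-yl]oxolan-2-one F8 with the same inversion. Et3SiOTf/2,6-lutidine gives (5R)-5-[(2S)-6-methyl-2-(triethylsilyloxy)hept-5-en-2-yl]oxolan-2-one F9. LiN(iPr)2 and prenyl bromide then give 7.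

3. Step 5. The aldol addition at the congested quaternary carbon may reverse, with erosion of facial selectivity. The fallback uses an irreversible C-acylation, sets out from 7 and comes back at 10, so that steps 5 and 6 are replaced. LiN(iPr)2 and Me3SiCl convert 7 into trimethyl{[(5R)-3-(3-methylbut-2-en-1-yl)-5-[(2S)-6-methyl-2-(triethylsilyloxy)hept-5-en-2-yl]-4,5-dihydrofuran-2-yl]oxy}silane F10. A TiCl4-mediated Claisen condensation of F10 with 2-methylpropanoyl chloride (CH2Cl2, −78 °C) should give 10, again by approach anti to the C5 substituent.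

**Further compounds**
F1 | step 9 | (2R)-2-methylbutanoyl chloride | CC[C@@H](C)C(=O)Cl
F2 | step 9 | (2R)-2-methyl-1-(2,4,6-trihydroxyphenyl)butan-1-one | CC[C@@H](C)C(=O)c1c(O)cc(O)cc1O
F3 | step 9 | 4,4-dimethyl-2-[(2R)-2-methylbutanoyl]cyclohexane-1,3,5-trione (drawn as an enol) | CC[C@@H](C)C(=O)C1=C(O)CC(=O)C(C)(C)C1=O
F4 | step 9 | 4,4-dimethyl-2-[(2R)-2-methylbutanoyl]-6-(3-methylbut-2-en-1-yl)cyclohexane-1,3,5-trione (drawn as an enol) | CC[C@@H](C)C(=O)C1=C(O)C(CC=C(C)C)C(=O)C(C)(C)C1=O
F5 | step 3 | (2R,3S)-3-methyl-3-(4-methylpent-3-en-1-yl)oxirane-2-carbaldehyde | O=C[C@@H]1O[C@@]1(C)CCC=C(C)C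
F6 | step 3 | methyl (2E)-3-[(2S,3S)-3-methyl-3-(4-methylpent-3-en-1-yl)oxiran-2-yl]prop-2-enoate | COC(=O)/C=C/[C@@H]1O[C@@]1(C)CCC=C(C)C
F7 | step 3 | methyl 3-[(2S,3S)-3-methyl-3-(4-methylpent-3-en-1-yl)oxiran-2-yl]propanoate | COC(=O)CC[C@@H]1O[C@@]1(C)CCC=C(C)C
F8 | step 3 | (5R)-5-[(2S)-2-hydroxy-6-methylhept-5-en-2-yl]oxolan-2-one | O=C1O[C@@H]([C@@](C)(O)CCC=C(C)C)CC1
F9 | step 3 | (5R)-5-[(2S)-6-methyl-2-(triethylsilyloxy)hept-5-en-2-yl]oxolan-2-one | O=C1O[C@@H]([C@@](C)(O[Si](CC)(CC)CC)CCC=C(C)C)CC1
F10 | step 5 | trimethyl{[(5R)-3-(3-methylbut-2-en-1-yl)-5-[(2S)-6-methyl-2-(triethylsilyloxy)hept-5-en-2-yl]-4,5-dihydrofuran-2-yl]oxy}silane | C[Si](C)(C)OC1=C(CC=C(C)C)C[C@H]([C@@](C)(O[Si](CC)(CC)CC)CCC=C(C)C)O1
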